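Retrosynthesis: once the O-protecting groups are off, the C3–O bond is cut first (flavonol to flavone). Ring C is then opened at three bonds at once (C4a–C4, C4–C3, O1–C2), and the C8–CH2 bond between ring A and the side chain is cut last.
Enabling feature: O1 is the oxygen on C8a, and C8a lies between the chain-bearing C8 and C4a. With O5 blocked and O7 para to C4a, an iodide on C4a can only fuse ring C next to C8; CO becomes C4 and a ring B arylacetylene supplies C3 and C2.
Forward order: chain fragment, ring A building block, C8–CH2 Negishi union, C4a iodination, methyl addition, phenol release, one-step closure of ring C with ring B attached, C3 hydroxylation, deprotection. Rings A and B are bought; only ring C is made.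
Stereochemistry: the single (R) centre is C4 of (R)-limonene. Cleavage of C1=C2, excision of C2 as CO2 and methyl addition to the C1 ketone never touch it.
Protecting groups: O5 is carried as a triisopropylsilyl ether and ring B as MOM ethers that are cleaved without protic acid, so the isopropenyl group and the tertiary carbinol never meet a strong acid or a demethylating Lewis acid.
Key step: step 14

Remark on the chemistry: flavone numbering (O1, C2 to C8a, primed atoms for ring B) is also used for the ring A intermediates. CIP analysis of the target SMILES gives (R) at the chain stereocentre, which is the spatial arrangement of C4 in (R)-limonene. Descriptors that read (S) on the way reflect only the higher rank of CH2I or CH2Zn.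

Step 1
Reactants: 1 (R)-limonene
Product: 2 (4R)-limonene 1,2-oxide (mixture of cis and trans epoxides)
Conditions: mCPBA (1.0 equiv), CH2Cl2, 0 °C
Reagents that add atoms: mCPBA (3-chloroperoxybenzoic acid), O=C(OO)c1cccc(Cl)c1
Why: Prilezhaev epoxidation follows alkene nucleophilicity, so one equivalent of peracid should take the trisubstituted C1=C2 ring alkene and spare the 1,1-disubstituted isopropenyl group, and the epimer mixture at C1 and C2 is harmless because both centres are erased in step 2.

Step 2
Reactants: 2 (4R)-limonene 1,2-oxide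
Product: 4 (3R)-6-oxo-3-(prop-1-en-2-yl)heptanal, via diol 3 (not isolated)
Conditions: H5IO6, THF–H2O, 0 °C to rt
Reagents that add atoms: water, O
Why: Aqueous periodic acid opens the epoxide to diol 3 and cleaves it at once (Malaprade glycol cleavage), which makes C1 the methyl ketone and C2 the aldehyde while the isolated isopropenyl group and the stereocentre, which carries no acidic hydrogen, stay as they are.

Step 3
Reactants: 4 (3R)-6-oxo-3-(prop-1-en-2-yl)heptanal
Product: 5 (3R)-6-oxo-3-(prop-1-en-2-yl)heptanoic acid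
Conditions: NaClO2, NaH2PO4, 2-methyl-2-butene, t-BuOH–H2O, 0 °C to rt
Reagents that add atoms: sodium chlorite NaClO2, [Na+].[O-]Cl=O
Why: Pinnick oxidation converts only the aldehyde, the ketone being inert to chlorite, and 2-methyl-2-butene intercepts the hypochlorous acid that could otherwise add to the isopropenyl group.

Step 4
Reactants: 5 (3R)-6-oxo-3-(prop-1-en-2-yl)heptanoic acid
Product: 7 (5S)-5-(iodomethyl)-6-methylhept-6-en-2-one, via Barton ester 6 (not isolated)
Conditions: N-hydroxypyridine-2-thione, DCC, CH2Cl2, 0 °C, dark; then CHI3, tungsten lamp, rt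
Reagents that add atoms: iodoform CHI3, IC(I)I
Why: Barton decarboxylative iodination: photolysis of thiohydroxamate ester 6 releases CO2 and a primary alkyl radical that should abstract iodine from CHI3 far faster than a 3-butenyl radical can close onto its own alkene, so the former C2 of limonene is excised, the neighbouring stereocentre keeps its arrangement, and the ketone and the alkene tolerate this neutral radical chain.

Step 5
Reactants: 8 phloroglucinol
Product: 9 5-(triisopropylsilyloxy)benzene-1,3-diol
Conditions: iPr3SiCl (1 equiv), imidazole, 8 (3 equiv), DMF, 0 °C to rt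
Reagents that add atoms: chlorotriisopropylsilane, CC(C)[Si](Cl)(C(C)C)C(C)C
Why: Silyl ether formation with a bulky chlorosilane as the limiting reagent and the cheap triol in excess should stop at the monoether, the surplus water-soluble phloroglucinol being washed out, and this group marks the oxygen that becomes O5 and can later be removed by fluoride instead of a Lewis acid.

Step 6
Reactants: 9 5-(triisopropylsilyloxy)benzene-1,3-diol
Product: 10 [3,5-bis(methoxymethoxy)phenoxy]triisopropylsilane
Conditions: MOMCl, iPr2NEt, CH2Cl2, 0 °C to rt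
Reagents that add atoms: chloromethyl methyl ether, COCCl
Why: O-Alkylation of the two remaining phenols with MOMCl and a hindered amine base is routine acetal protection, leaves the aryl silyl ether intact and installs the two chelating groups needed for the next metalation.

Step 7
Reactants: 10 [3,5-bis(methoxymethoxy)phenoxy]triisopropylsilane
Product: 12 [4-iodo-3,5-bis(methoxymethoxy)phenoxy]triisopropylsilane, via aryllithium 11 (not isolated)
Conditions: n-BuLi, THF, 0 °C; then I2, −78 °C
Reagents that add atoms: iodine, II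
Why: Directed ortho-metalation takes place at the carbon flanked by both chelating OMOM groups, the two other ring positions being shielded by the bulky and non-coordinating silyloxy group, and iodine quench of aryllithium 11 fixes the future C8 as the coupling site.

Step 8
Reactants: 7 (5S)-5-(iodomethyl)-6-methylhept-6-en-2-one; 12 [4-iodo-3,5-bis(methoxymethoxy)phenoxy]triisopropylsilane
Product: 14 (5R)-5-{[2,6-bis(methoxymethoxy)-4-(triisopropylsilyloxy)phenyl]methyl}-6-methylhept-6-en-2-one, via alkylzinc iodide 13 (not isolated)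
Conditions: 7, Zn dust, LiCl, THF, 25 °C; then 12, Pd(OAc)2 (3 mol %), SPhos (6 mol %), THF, 25 to 40 °C
Reagents that add atoms: none
Why: Negishi sp3–sp2 cross-coupling: zinc insertion into the primary iodide in the presence of LiCl tolerates the ketone, and the bulky electron-rich biaryl phosphine should drive reductive elimination from the crowded aryl(alkyl)palladium faster than β-hydride loss at the stereocentre, so the C8–CH2 bond forms with the configuration retained.

Step 9
Reactants: 14 (5R)-5-{[2,6-bis(methoxymethoxy)-4-(triisopropylsilyloxy)phenyl]methyl}-6-methylhept-6-en-2-one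
Product: 15 (5R)-5-{[3-iodo-2,6-bis(methoxymethoxy)-4-(triisopropylsilyloxy)phenyl]methyl}-6-methylhept-6-en-2-one
Conditions: NIS (1.0 equiv), MeCN, 0 °C, dark
Reagents that add atoms: N-iodosuccinimide, O=C1CCC(=O)N1I
Why: Electrophilic aromatic iodination: the trioxygenated ring is far more nucleophilic than the isopropenyl group, its two free positions are equivalent by symmetry so only one monoiodide can arise, and running the step on the ketone in dry acid-free MeCN leaves the alkene without an internal or external nucleophile for iodo-functionalisation.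

Step 10
Reactants: 15 (5R)-5-{[3-iodo-2,6-bis(methoxymethoxy)-4-(triisopropylsilyloxy)phenyl]methyl}-6-methylhept-6-en-2-one
Product: 16 (5R)-5-{[3-iodo-2,6-bis(methoxymethoxy)-4-(triisopropylsilyloxy)phenyl]methyl}-2,6-dimethylhept-6-en-2-ol
Conditions: MeMgBr, THF, −78 to −20 °C
Reagents that add atoms: methylmagnesium bromide MeMgBr, C[Mg]Br
Why: Grignard 1,2-addition to the methyl ketone is fast at low temperature whereas MeMgBr does not exchange with an electron-rich aryl iodide under these conditions, and the new carbinol carbon bears two methyl groups and is therefore not a stereocentre.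

Step 11
Reactants: 16 (5R)-5-{[3-iodo-2,6-bis(methoxymethoxy)-4-(triisopropylsilyloxy)phenyl]methyl}-2,6-dimethylhept-6-en-2-ol
Product: 18 2-[(2R)-5-hydroxy-5-methyl-2-(prop-1-en-2-yl)hexyl]-4-iodo-5-(triisopropylsilyloxy)benzene-1,3-diol, via tris(trimethylsilyl) ether 17 (not isolated)
Conditions: Me3SiOTf, 2,2'-bipyridyl, MeCN, 0 °C to rt; then H2O, rt
Reagents that add atoms: none
Why: The silyl triflate and 2,2'-bipyridyl method for aromatic MOM ethers turns each ArO–CH2OMe into ArO–SiMe3 under buffered aprotic conditions and water then frees the phenols and the transiently silylated carbinol in a weakly acidic medium, which avoids the protic acid that would protodeiodinate the ring, ionise the carbinol or add a phenol across the isopropenyl group, while the hindered O5 silyl ether stays.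

Step 12
Reactants: 19 2,4-dihydroxybenzaldehyde
Product: 20 2,4-bis(methoxymethoxy)benzaldehyde
Conditions: MOMCl, iPr2NEt, CH2Cl2, 0 °C to rt
Reagents that add atoms: chloromethyl methyl ether, COCCl
Why: Routine MOM acetal protection of both phenols, the chelated 2-OH included when reagent and base are used in excess, gives ethers that are stable to amines, CO and amide bases and whose 2'-oxygen can later help to hold lithium at C3.

Step 13
Reactants: 20 2,4-bis(methoxymethoxy)benzaldehyde
Product: 21 1-ethynyl-2,4-bis(methoxymethoxy)benzene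
Conditions: dimethyl (1-diazo-2-oxopropyl)phosphonate, K2CO3, MeOH, rt
Reagents that add atoms: dimethyl (1-diazo-2-oxopropyl)phosphonate, COP(=O)(OC)C(=[N+]=[N-])C(C)=O
Why: The Ohira–Bestmann variant of the Seyferth–Gilbert homologation converts the aryl aldehyde into the terminal alkyne in one step under mild carbonate conditions that MOM ethers tolerate.

Step 14
Reactants: 18 2-[(2R)-5-hydroxy-5-methyl-2-(prop-1-en-2-yl)hexyl]-4-iodo-5-(triisopropylsilyloxy)benzene-1,3-diol; 21 1-ethynyl-2,4-bis(methoxymethoxy)benzene; 22 carbon monoxide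
Product: 25 2-[2,4-bis(methoxymethoxy)phenyl]-7-hydroxy-8-[(2R)-5-hydroxy-5-methyl-2-(prop-1-en-2-yl)hexyl]-5-(triisopropylsilyloxy)-4H-chromen-4-one, via ynone 23 (not isolated), via enaminone 24 (not isolated)
Conditions: PdCl2(dppf) (5 mol %), CO (5 bar), Et2NH–DMF, 60 °C
Reagents that add atoms: carbon monoxide (compound 22), [C-]#[O+]
Why: Zerovalent palladium generated from PdCl2(dppf) inserts into the C4a–I bond of 18, migratory insertion of CO gives the aroylpalladium iodide (C4a–C4), and the amine-deprotonated alkyne 21 is transferred to palladium and reductively eliminated as ynone 23 (C4–C3). Et2NH then adds to the alkyne terminus C2 to give enaminone 24, and the C8a phenol displaces the amine by addition–elimination, which amounts to a 6-endo closure of ring C (O1–C2) and returns the Et2NH. The closest known reaction type is the palladium-catalysed carbonylative annulation of ortho-iodophenols with terminal arylacetylenes in secondary amines, that is, a copper-free carbonylative Sonogashira coupling followed by oxa-Michael cyclisation. No stereocentre is created, and the (R) centre of the chain, separated from ring A by a CH2 group, takes no part. Three selectivities are needed: flavone over aurone, secured because the enaminone path places the electrophilic site at C2 and shuts off 5-exo attack at C3; 8-alkyl over 6-alkyl, secured because O5 carries the triisopropylsilyl group and O7 is para to C4a, so only the C8a oxygen can reach C2; and carbonylative over direct alkynylation, favoured by the absence of copper, by CO pressure and by the electron-rich, doubly ortho-substituted arylpalladium that takes up CO readily. The 7-OH, the tertiary carbinol, the isopropenyl group and the MOM ethers have no reaction channel under these mildly basic conditions.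

Step 15
Reactants: 25 2-[2,4-bis(methoxymethoxy)phenyl]-7-hydroxy-8-[(2R)-5-hydroxy-5-methyl-2-(prop-1-en-2-yl)hexyl]-5-(triisopropylsilyloxy)-4H-chromen-4-one
Product: 26 2-[2,4-bis(methoxymethoxy)phenyl]-7-(triethylsilyloxy)-8-[(2R)-5-methyl-2-(prop-1-en-2-yl)-5-(triethylsilyloxy)hexyl]-5-(triisopropylsilyloxy)-4H-chromen-4-one
Conditions: Et3SiOTf, 2,6-lutidine, CH2Cl2, 0 °C
Reagents that add atoms: triethylsilyl trifluoromethanesulfonate, CC[Si](CC)(CC)OS(=O)(=O)C(F)(F)F
Why: Silylation with a silyl triflate and 2,6-lutidine is strong enough for the tertiary carbinol as well as the 7-phenol and so removes both acidic protons before the metalation, while aromatic MOM ethers survive brief exposure at 0 °C when lutidine is the base.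

Step 16
Reactants: 26 2-[2,4-bis(methoxymethoxy)phenyl]-7-(triethylsilyloxy)-8-[(2R)-5-methyl-2-(prop-1-en-2-yl)-5-(triethylsilyloxy)hexyl]-5-(triisopropylsilyloxy)-4H-chromen-4-one
Product: 29 2-[2,4-bis(methoxymethoxy)phenyl]-3-hydroxy-7-(triethylsilyloxy)-8-[(2R)-5-methyl-2-(prop-1-en-2-yl)-5-(triethylsilyloxy)hexyl]-5-(triisopropylsilyloxy)-4H-chromen-4-one, via 3-lithioflavone 27 (not isolated), via boronate 28 (not isolated)
Conditions: LiN(iPr)2, THF, −78 °C; B(OMe)3, −78 to 0 °C; then AcOH, 30 % H2O2, 0 °C to rt
Reagents that add atoms: hydrogen peroxide, OO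
Why: Lithiation–borylation–oxidation, known for 5,7-dialkoxyflavones: the amide base removes the C3 hydrogen, the only acidic C–H, the lithium being held between the C4 carbonyl and the 2'-OMOM oxygen, B(OMe)3 traps 27 as boronate 28, and buffered peroxide converts C–B into C–O without epoxidising the unactivated isopropenyl group.

Step 17
Reactants: 29 2-[2,4-bis(methoxymethoxy)phenyl]-3-hydroxy-7-(triethylsilyloxy)-8-[(2R)-5-methyl-2-(prop-1-en-2-yl)-5-(triethylsilyloxy)hexyl]-5-(triisopropylsilyloxy)-4H-chromen-4-one
Product: 30 2-[2,4-bis(methoxymethoxy)phenyl]-3,5,7-trihydroxy-8-[(2R)-5-hydroxy-5-methyl-2-(prop-1-en-2-yl)hexyl]-4H-chromen-4-one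
Conditions: Bu4NF, AcOH, THF, 0 °C to rt, argon
Reagents that add atoms: none
Why: Fluoride-induced desilylation buffered with AcOH cleaves the two aryl silyl ethers and the tertiary triethylsilyl ether without strong acid or free phenoxide base, so the oxidation-prone flavonol, the alkene, the carbinol and the MOM ethers are all preserved.

Step 18
Reactants: 30 2-[2,4-bis(methoxymethoxy)phenyl]-3,5,7-trihydroxy-8-[(2R)-5-hydroxy-5-methyl-2-(prop-1-en-2-yl)hexyl]-4H-chromen-4-one
Product: 32 kushenol G, via hexakis(trimethylsilyl) ether 31 (not isolated)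
Conditions: Me3SiOTf (excess), 2,2'-bipyridyl, MeCN, 0 °C to rt; then H2O, rt
Reagents that add atoms: none
Why: The same silyl triflate and 2,2'-bipyridyl cleavage of aromatic MOM ethers, run with enough reagent to silylate every hydroxyl in passing, exchanges the two ring B acetals for trimethylsilyl ethers, and mild aqueous hydrolysis of 31 then liberates all six hydroxyls, so the isopropenyl group and the tertiary carbinol next to the free 7-OH never meet a strong protic acid.

Compound list
1 | (R)-limonene, (4R)-1-methyl-4-(prop-1-en-2-yl)cyclohex-1-ene | CC1=CC[C@@H](CC1)C(C)=C | starting material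
2 | (4R)-limonene 1,2-oxide, mixture of cis and trans epoxides | CC12OC1C[C@@H](CC2)C(C)=C | intermediate
3 | (4R)-1-methyl-4-(prop-1-en-2-yl)cyclohexane-1,2-diol (not isolated) | CC1(O)C(O)C[C@@H](CC1)C(C)=C | intermediate
4 | (3R)-6-oxo-3-(prop-1-en-2-yl)heptanal | C=C(C)[C@H](CCC(C)=O)CC=O | intermediate
5 | (3R)-6-oxo-3-(prop-1-en-2-yl)heptanoic acid | C=C(C)[C@H](CCC(C)=O)CC(=O)O | intermediate
6 | 2-thioxopyridin-1(2H)-yl (3R)-6-oxo-3-(prop-1-en-2-yl)heptanoate, Barton ester (not isolated) | C=C(C)[C@H](CCC(C)=O)CC(=O)On1ccccc1=S | intermediate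
7 | (5S)-5-(iodomethyl)-6-methylhept-6-en-2-one | C=C(C)[C@H](CCC(C)=O)CI | intermediate
8 | phloroglucinol, benzene-1,3,5-triol | Oc1cc(O)cc(O)c1 | starting material
9 | 5-(triisopropylsilyloxy)benzene-1,3-diol | CC(C)[Si](Oc1cc(O)cc(O)c1)(C(C)C)C(C)C | intermediate
10 | [3,5-bis(methoxymethoxy)phenoxy]triisopropylsilane | COCOc1cc(OCOC)cc(O[Si](C(C)C)(C(C)C)C(C)C)c1 | intermediate
11 | [2,6-bis(methoxymethoxy)-4-(triisopropylsilyloxy)phenyl]lithium (not isolated) | [Li]c1c(OCOC)cc(O[Si](C(C)C)(C(C)C)C(C)C)cc1OCOC | intermediate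
12 | [4-iodo-3,5-bis(methoxymethoxy)phenoxy]triisopropylsilane | COCOc1cc(O[Si](C(C)C)(C(C)C)C(C)C)cc(OCOC)c1I | intermediate
13 | [(2S)-5-oxo-2-(prop-1-en-2-yl)hexyl]zinc iodide (not isolated) | C=C(C)[C@H](CCC(C)=O)C[Zn]I | intermediate
14 | (5R)-5-{[2,6-bis(methoxymethoxy)-4-(triisopropylsilyloxy)phenyl]methyl}-6-methylhept-6-en-2-one | C=C(C)[C@H](CCC(C)=O)Cc1c(OCOC)cc(O[Si](C(C)C)(C(C)C)C(C)C)cc1OCOC | intermediate
15 | (5R)-5-{[3-iodo-2,6-bis(methoxymethoxy)-4-(triisopropylsilyloxy)phenyl]methyl}-6-methylhept-6-en-2-one | C=C(C)[C@H](CCC(C)=O)Cc1c(OCOC)cc(O[Si](C(C)C)(C(C)C)C(C)C)c(I)c1OCOC | intermediate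
16 | (5R)-5-{[3-iodo-2,6-bis(methoxymethoxy)-4-(triisopropylsilyloxy)phenyl]methyl}-2,6-dimethylhept-6-en-2-ol | C=C(C)[C@H](CCC(C)(C)O)Cc1c(OCOC)cc(O[Si](C(C)C)(C(C)C)C(C)C)c(I)c1OCOC | intermediate
17 | tris(trimethylsilyl) ether of 18 (both phenols and the carbinol; not isolated) | C=C(C)[C@H](CCC(C)(C)O[Si](C)(C)C)Cc1c(O[Si](C)(C)C)cc(O[Si](C(C)C)(C(C)C)C(C)C)c(I)c1O[Si](C)(C)C | intermediate
18 | 2-[(2R)-5-hydroxy-5-methyl-2-(prop-1-en-2-yl)hexyl]-4-iodo-5-(triisopropylsilyloxy)benzene-1,3-diol | C=C(C)[C@H](CCC(C)(C)O)Cc1c(O)cc(O[Si](C(C)C)(C(C)C)C(C)C)c(I)c1O | intermediate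
19 | 2,4-dihydroxybenzaldehyde | O=Cc1ccc(O)cc1O | starting material
20 | 2,4-bis(methoxymethoxy)benzaldehyde | COCOc1ccc(C=O)c(OCOC)c1 | intermediate
21 | 1-ethynyl-2,4-bis(methoxymethoxy)benzene | C#Cc1ccc(OCOC)cc1OCOC | intermediate
22 | carbon monoxide | [C-]#[O+] | starting material
23 | 1-{2,4-dihydroxy-3-[(2R)-5-hydroxy-5-methyl-2-(prop-1-en-2-yl)hexyl]-6-(triisopropylsilyloxy)phenyl}-3-[2,4-bis(methoxymethoxy)phenyl]prop-2-yn-1-one (not isolated) | C=C(C)[C@H](CCC(C)(C)O)Cc1c(O)cc(O[Si](C(C)C)(C(C)C)C(C)C)c(C(=O)C#Cc2ccc(OCOC)cc2OCOC)c1O | intermediate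
24 | 3-(diethylamino)prop-2-en-1-one adduct of 23 with Et2NH, alkene geometry not fixed (not isolated) | C=C(C)[C@H](CCC(C)(C)O)Cc1c(O)cc(O[Si](C(C)C)(C(C)C)C(C)C)c(C(=O)C=C(N(CC)CC)c2ccc(OCOC)cc2OCOC)c1O | intermediate
25 | 2-[2,4-bis(methoxymethoxy)phenyl]-7-hydroxy-8-[(2R)-5-hydroxy-5-methyl-2-(prop-1-en-2-yl)hexyl]-5-(triisopropylsilyloxy)-4H-chromen-4-one | C=C(C)[C@H](CCC(C)(C)O)Cc1c(O)cc(O[Si](C(C)C)(C(C)C)C(C)C)c2c(=O)cc(-c3ccc(OCOC)cc3OCOC)oc12 | intermediate
26 | 7-O,carbinol-O-bis(triethylsilyl) ether of 25 | C=C(C)[C@H](CCC(C)(C)O[Si](CC)(CC)CC)Cc1c(O[Si](CC)(CC)CC)cc(O[Si](C(C)C)(C(C)C)C(C)C)c2c(=O)cc(-c3ccc(OCOC)cc3OCOC)oc12 | intermediate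
27 | 3-lithio derivative of 26 (not isolated) | C=C(C)[C@H](CCC(C)(C)O[Si](CC)(CC)CC)Cc1c(O[Si](CC)(CC)CC)cc(O[Si](C(C)C)(C(C)C)C(C)C)c2c(=O)c([Li])c(-c3ccc(OCOC)cc3OCOC)oc12 | intermediate
28 | dimethyl boronate at C3 of 26 (not isolated) | C=C(C)[C@H](CCC(C)(C)O[Si](CC)(CC)CC)Cc1c(O[Si](CC)(CC)CC)cc(O[Si](C(C)C)(C(C)C)C(C)C)c2c(=O)c(B(OC)OC)c(-c3ccc(OCOC)cc3OCOC)oc12 | intermediate
29 | 2-[2,4-bis(methoxymethoxy)phenyl]-3-hydroxy-7-(triethylsilyloxy)-8-[(2R)-5-methyl-2-(prop-1-en-2-yl)-5-(triethylsilyloxy)hexyl]-5-(triisopropylsilyloxy)-4H-chromen-4-one | C=C(C)[C@H](CCC(C)(C)O[Si](CC)(CC)CC)Cc1c(O[Si](CC)(CC)CC)cc(O[Si](C(C)C)(C(C)C)C(C)C)c2c(=O)c(O)c(-c3ccc(OCOC)cc3OCOC)oc12 | intermediate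
30 | 2-[2,4-bis(methoxymethoxy)phenyl]-3,5,7-trihydroxy-8-[(2R)-5-hydroxy-5-methyl-2-(prop-1-en-2-yl)hexyl]-4H-chromen-4-one | C=C(C)[C@H](CCC(C)(C)O)Cc1c(O)cc(O)c2c(=O)c(O)c(-c3ccc(OCOC)cc3OCOC)oc12 | intermediate
31 | hexakis(trimethylsilyl) ether of 32 (not isolated) | C=C(C)[C@H](CCC(C)(C)O[Si](C)(C)C)Cc1c(O[Si](C)(C)C)cc(O[Si](C)(C)C)c2c(=O)c(O[Si](C)(C)C)c(-c3ccc(O[Si](C)(C)C)cc3O[Si](C)(C)C)oc12 | intermediate
32 | kushenol G, 2-(2,4-dihydroxyphenyl)-3,5,7-trihydroxy-8-[(2R)-5-hydroxy-5-methyl-2-(prop-1-en-2-yl)hexyl]-4H-chromen-4-one | C=C(C)[C@H](CCC(C)(C)O)Cc1c(O)cc(O)c2c(=O)c(O)c(-c3ccc(O)cc3O)oc12 | target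

Total step count: 18.
Longest linear sequence: 13 steps (1–4, 8–11, 14–18).

Steps most likely to fail

1. Step 14.
- What may go wrong: oxidative addition may be slow at an iodide wedged between a phenoxide and a bulky silyl ether.
- The alkyne may be taken up before CO, which means direct alkynylation followed by 5-endo closure.
- Et2NH may capture the aroylpalladium (aminocarbonylation).
- The O5 silyl group may be lost before ring closure, which would allow closure through the wrong oxygen.
- Fallback (polar assembly of the ynone, without palladium or CO): it sets out from 18 and 21. Et3SiCl and imidazole cap only the two phenols of 18 to give the bis(triethylsilyl) ether F1. iPrMgCl·LiCl, whose first equivalent deprotonates the carbinol, then effects iodine–magnesium exchange to the arylmagnesium chloride F2; magnesium is chosen over lithium so that the ortho silyloxy groups do not migrate to carbon. In parallel, 21 is deprotonated with n-BuLi to the lithium acetylide F3 and formylated with DMF to 3-[2,4-bis(methoxymethoxy)phenyl]prop-2-ynal F4. Addition of F2 to F4 gives the propargylic alcohol F5, whose carbinol epimers are erased in the next operation. MnO2 oxidises only this activated alcohol to the silylated ynone F6. Et2NH in MeOH strips the two carbonyl-activated aryl triethylsilyl ethers to give 23 and closes ring C through 24, so the sequence comes back to the route at 25.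

2. Step 8.
- What may go wrong: β-hydride loss from the alkylpalladium at the allylic C–H, which is the stereocentre, may compete with reductive elimination, and re-insertion would erode the configuration.
- Transmetalation to the doubly ortho-substituted arylpalladium may be slow.
- The carbon–zinc bond may add to its own ketone.
- Fallback (reversed polarity under copper catalysis, with no alkylpalladium and no ketone): it sets out from 7 and 11. MeMgBr at −78 °C converts 7 into (5S)-5-(iodomethyl)-2,6-dimethylhept-6-en-2-ol F7, and Me3SiCl with imidazole gives its trimethylsilyl ether F8. Aryllithium 11 is transmetalated with MgBr2 to the arylmagnesium bromide F9, which is alkylated by F8 in a Kochi-type coupling (Li2CuCl4 5 mol %, NMP, THF, 0 °C) to the coupled silyl ether F10. NIS in MeCN gives the ring iodide F11. The conditions of step 11 take F11 to 17, and the sequence comes back to the route at 18.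

3. Step 4.
- What may go wrong: recombination of the alkyl radical with the pyridylthiyl fragment may outrun iodine transfer.
- The chain-carrying diiodomethyl radical may add to the isopropenyl group.
- The homoallyl radical may close reversibly onto its alkene, a vinyl shift that would destroy the stereocentre.
- Fallback (decarboxylative arylation, in which the alkyl fragment is handed to nickel rather than to an iodine donor; it replaces steps 4 and 8 and the iodine quench of step 7): it sets out from 5 and 11. N-Hydroxyphthalimide with diisopropylcarbodiimide and DMAP converts 5 into the redox-active ester F12. Aryllithium 11 is transmetalated with ZnCl2 to the arylzinc chloride F13. NiCl2(dme) (20 mol %) with 4,4'-di-tert-butyl-2,2'-bipyridine in THF–DMF at rt joins the two with loss of CO2, and the sequence comes back to the route at 14.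

Further compounds
F1 | step 14 | 1,3-bis(triethylsilyl) ether of 18 | C=C(C)[C@H](CCC(C)(C)O)Cc1c(O[Si](CC)(CC)CC)cc(O[Si](C(C)C)(C(C)C)C(C)C)c(I)c1O[Si](CC)(CC)CC
F2 | step 14 | arylmagnesium chloride from F1 (carbinol as chloromagnesium alkoxide) | C=C(C)[C@H](CCC(C)(C)O[Mg]Cl)Cc1c(O[Si](CC)(CC)CC)cc(O[Si](C(C)C)(C(C)C)C(C)C)c([Mg]Cl)c1O[Si](CC)(CC)CC
F3 | step 14 | {[2,4-bis(methoxymethoxy)phenyl]ethynyl}lithium | [Li]C#Cc1ccc(OCOC)cc1OCOC
F4 | step 14 | 3-[2,4-bis(methoxymethoxy)phenyl]prop-2-ynal | O=CC#Cc1ccc(OCOC)cc1OCOC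
F5 | step 14 | 1-{3-[(2R)-5-hydroxy-5-methyl-2-(prop-1-en-2-yl)hexyl]-2,4-bis(triethylsilyloxy)-6-(triisopropylsilyloxy)phenyl}-3-[2,4-bis(methoxymethoxy)phenyl]prop-2-yn-1-ol, both carbinol epimers | C=C(C)[C@H](CCC(C)(C)O)Cc1c(O[Si](CC)(CC)CC)cc(O[Si](C(C)C)(C(C)C)C(C)C)c(C(O)C#Cc2ccc(OCOC)cc2OCOC)c1O[Si](CC)(CC)CC
F6 | step 14 | 2,4-bis(triethylsilyl) ether of ynone 23 | C=C(C)[C@H](CCC(C)(C)O)Cc1c(O[Si](CC)(CC)CC)cc(O[Si](C(C)C)(C(C)C)C(C)C)c(C(=O)C#Cc2ccc(OCOC)cc2OCOC)c1O[Si](CC)(CC)CC
F7 | step 8 | (5S)-5-(iodomethyl)-2,6-dimethylhept-6-en-2-ol | C=C(C)[C@H](CCC(C)(C)O)CI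
F8 | step 8 | {[(5S)-5-(iodomethyl)-2,6-dimethylhept-6-en-2-yl]oxy}trimethylsilane | C=C(C)[C@H](CCC(C)(C)O[Si](C)(C)C)CI
F9 | step 8 | [2,6-bis(methoxymethoxy)-4-(triisopropylsilyloxy)phenyl]magnesium bromide | Br[Mg]c1c(OCOC)cc(O[Si](C(C)C)(C(C)C)C(C)C)cc1OCOC
F10 | step 8 | trimethylsilyl ether of (5R)-5-{[2,6-bis(methoxymethoxy)-4-(triisopropylsilyloxy)phenyl]methyl}-2,6-dimethylhept-6-en-2-ol | C=C(C)[C@H](CCC(C)(C)O[Si](C)(C)C)Cc1c(OCOC)cc(O[Si](C(C)C)(C(C)C)C(C)C)cc1OCOC
F11 | step 8 | trimethylsilyl ether of 16 | C=C(C)[C@H](CCC(C)(C)O[Si](C)(C)C)Cc1c(OCOC)cc(O[Si](C(C)C)(C(C)C)C(C)C)c(I)c1OCOC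
F12 | step 4 | 1,3-dioxoisoindolin-2-yl (3R)-6-oxo-3-(prop-1-en-2-yl)heptanoate | C=C(C)[C@H](CCC(C)=O)CC(=O)ON1C(=O)c2ccccc2C1=O
F13 | step 4 | [2,6-bis(methoxymethoxy)-4-(triisopropylsilyloxy)phenyl]zinc chloride | Cl[Zn]c1c(OCOC)cc(O[Si](C(C)C)(C(C)C)C(C)C)cc1OCOC
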